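Ring B (the central benzene) carries two para oxygens, the methoxy oxygen and the oxygen bridging to quinone ring C, with aryloxy, methyl, H and isopropyl on the other four carbons; it is therefore made as a 1,4-benzoquinone. The key step builds that quinone from two 1,2-diketones: the ArO–CH2 carbon of an aryloxy diketone (ring A already attached through the ether oxygen) condenses with a biacetyl carbonyl, and the far biacetyl methyl condenses with the isopropyl ketone, forming the C(OAr)=C(CH3) and CH=C(i-Pr) bonds and the ring in one operation. Reduction, methylation of the exposed hydroxyl and addition–elimination on a bromothymoquinone (ring C) complete the target.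

Key step: step 6

Remark on stereochemistry: the target SMILES holds no stereocentre and no stereogenic double bond, and the diaryl ether axes are taken as freely rotating, so the compound is treated as achiral and no stereocontrol is needed.

Abbreviation: Ar = 2-isopropyl-4-methoxy-5-methylphenyl (ring A).

Step 1
Reactants: 1 thymol (2-isopropyl-5-methylphenol)
Product: 2 4-bromothymol (4-bromo-2-isopropyl-5-methylphenol)
Conditions: NBS (1.0 equiv), MeCN, 0 °C → rt
Reagents that add atoms: N-bromosuccinimide, O=C1CCC(=O)N1Br
Why: Electrophilic aromatic bromination, in which the hydroxyl directs NBS to its free para position, the most activated and most accessible site of thymol in MeCN.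

Step 2
Reactants: 2 4-bromothymol
Product: 3 4-methoxythymol (2-isopropyl-4-methoxy-5-methylphenol)
Conditions: NaOMe (5 equiv), CuI (10 mol %), MeOH/DMF, 110 °C; aq. HCl work-up
Reagents that add atoms: sodium methoxide, C[O-].[Na+]
Why: Copper-catalysed Ullmann-type methoxylation of the aryl bromide, in which the free phenol is carried as its phenoxide and returned on acidification.

Step 3
Reactants: 4 3-methylbut-1-yne
Product: 6 4-methylpent-2-yn-1-ol, via lithium acetylide 5 (not isolated)
Conditions: n-BuLi (1.05 equiv), THF, −78 °C; (CH2O)n, −78 °C → rt; aq. HCl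
Reagents that add atoms: paraformaldehyde (reacts as formaldehyde), C=O
Why: Deprotonation of the terminal alkyne and addition of the acetylide to formaldehyde is the standard one-carbon extension to a primary propargylic alcohol.

Step 4
Reactants: 3 4-methoxythymol; 6 4-methylpent-2-yn-1-ol
Product: 7 1-isopropyl-5-methoxy-4-methyl-2-[(4-methylpent-2-yn-1-yl)oxy]benzene (ArO–CH2–C≡C–CH(CH3)2)
Conditions: PPh3, DIAD, THF, 0 °C → rt
Reagents that add atoms: none
Why: Mitsunobu etherification, in which the phenol is acidic enough to protonate the betaine and the activated primary propargylic alcohol is displaced by SN2, so no separate propargylic bromide is needed.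

Step 5
Reactants: 7 aryl propargyl ether
Product: 8 1-(2-isopropyl-4-methoxy-5-methylphenoxy)-4-methylpentane-2,3-dione (ArO–CH2–CO–CO–CH(CH3)2)
Conditions: KMnO4, NaHCO3, MgSO4, acetone/H2O, 0 °C → rt
Reagents that add atoms: potassium permanganate, [K+].[O-][Mn](=O)(=O)=O
Why: Buffered permanganate oxidation of an internal dialkyl alkyne stops at the 1,2-diketone, and the neutral medium should leave the dialkoxyarene and its benzylic C–H bonds untouched, which is why RuO4-type oxidants are avoided.

Step 6
Reactants: 8 1-(2-isopropyl-4-methoxy-5-methylphenoxy)-4-methylpentane-2,3-dione; 9 biacetyl (butane-2,3-dione)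
Product: 13 2-(2-isopropyl-4-methoxy-5-methylphenoxy)-6-isopropyl-3-methyl-1,4-benzoquinone (ring B as quinone), via lithium enolate 10 (not isolated), via lithium aldolate 11 (not isolated), via cyclic bis-aldol 12 (not isolated)
Conditions: LiHMDS (1.05 equiv), THF, −78 °C; cannulate into 9 (5 equiv), THF, −78 → 0 °C; evaporate, then TsOH·H2O (2.2 equiv), PhMe, 4 Å MS, 60 °C
Reagents that add atoms: none
Why: Proposed new method: enolate 10 is formed first at the OCH2 group, the only kinetically accessible acidic site of 8 (flanked by aryloxy and the 1,2-dicarbonyl), and adds to a carbonyl of the unhindered, activated biacetyl to give aldolate 11; on warming, proton transfer gives the methyl-ketone enolate, whose CH2 terminus attacks the isopropyl ketone to give 12, and acid then removes two molecules of water by β-elimination to give quinone 13 with no redox change. The closest known reaction type is the base-mediated self-condensation of biacetyl to 2,5-dimethyl-1,4-benzoquinone (aldol dimerisation, ring-closing aldol, double dehydration), here run as a crossed variant with one partner pre-enolised. Ring B closes by a 6-(enolendo)-exo-trig aldol addition, while closure onto the neighbouring C2 carbonyl would be a disfavoured 5-(enolendo)-exo-trig process. No stereocentre survives: those of 11 and 12 arise as mixtures and are erased by the dehydrations. The step needs crossed over self-condensation and the correct pairing of the four carbonyls; the first is secured by complete pre-formation of 10 and its inverse addition to excess biacetyl at −78 °C, the second by the fact that aldol addition is reversible until water is lost and only the pairing shown (ArO–CH to a biacetyl C=O, biacetyl CH3 to the isopropyl C=O) can lose two molecules of water to reach a six-membered quinone. The acidic finish keeps the aryloxyquinone, a vinylogous ester, away from nucleophilic base.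

Step 7
Reactants: 13 dimer quinone
Product: 14 2-(2-isopropyl-4-methoxy-5-methylphenoxy)-6-isopropyl-3-methylbenzene-1,4-diol
Conditions: Na2S2O4 (aq.), EtOAc, rt, Ar
Reagents that add atoms: none
Why: Dithionite reduces the quinone to the hydroquinone by two-electron transfer without touching the aryl ethers; the product should be kept under argon and used at once.

Step 8
Reactants: 14 dimer hydroquinone
Product: 15 2-(2-isopropyl-4-methoxy-5-methylphenoxy)-6-isopropyl-4-methoxy-3-methylphenol
Conditions: MeI (1.05 equiv), K2CO3 (1.1 equiv), acetone (degassed), rt, Ar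
Reagents that add atoms: iodomethane, CI
Why: Williamson O-methylation with one equivalent of MeI should take the hydroxyl flanked by CH3 and H, because the other hydroxyl is shielded on both sides by isopropyl and aryloxy.

Step 9
Reactants: 3 4-methoxythymol
Product: 16 2-bromo-6-isopropyl-4-methoxy-3-methylphenol
Conditions: NBS (1.0 equiv), i-Pr2NH (10 mol %), CH2Cl2, 0 °C
Reagents that add atoms: N-bromosuccinimide, O=C1CCC(=O)N1Br
Why: Amine-catalysed NBS bromination goes ortho to the free hydroxyl (the stronger director), at the position between OH and CH3, while the only other free position is meta to OH and wedged between isopropyl and OMe.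

Step 10
Reactants: 16 2-bromo-6-isopropyl-4-methoxy-3-methylphenol
Product: 17 2-bromo-6-isopropyl-3-methyl-1,4-benzoquinone
Conditions: PhI(OAc)2 (1.1 equiv), MeCN/H2O, 0 °C
Reagents that add atoms: water, O
Why: Hypervalent-iodine oxidation of a para-methoxyphenol, in which water adds at the methoxy-bearing carbon of the phenoxonium species and methanol is lost to give the para-quinone with the bromine retained.

Step 11
Reactants: 15 2-(2-isopropyl-4-methoxy-5-methylphenoxy)-6-isopropyl-4-methoxy-3-methylphenol; 17 2-bromo-6-isopropyl-3-methyl-1,4-benzoquinone
Product: 18 2-[2-(2-isopropyl-4-methoxy-5-methylphenoxy)-6-isopropyl-4-methoxy-3-methylphenoxy]-6-isopropyl-3-methyl-1,4-benzoquinone (target)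
Conditions: Cs2CO3 (1.2 equiv), 17 (1.3 equiv), MeCN, 0 °C → rt
Reagents that add atoms: none
Why: Addition–elimination (vinylogous acyl substitution) on a haloquinone, in which the caesium phenoxide adds at the bromine-bearing carbon and loss of bromide restores the quinone without any change in oxidation level.

Compound list
1 | thymol (2-isopropyl-5-methylphenol) | Cc1ccc(C(C)C)c(O)c1 | starting material
2 | 4-bromothymol (4-bromo-2-isopropyl-5-methylphenol) | Cc1cc(O)c(C(C)C)cc1Br | intermediate
3 | 4-methoxythymol (2-isopropyl-4-methoxy-5-methylphenol) | COc1cc(C(C)C)c(O)cc1C | intermediate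
4 | 3-methylbut-1-yne | CC(C)C#C | starting material
5 | lithium 3-methylbut-1-yn-1-ide (lithium acetylide, not isolated) | CC(C)C#C[Li] | intermediate
6 | 4-methylpent-2-yn-1-ol | CC(C)C#CCO | intermediate
7 | 1-isopropyl-5-methoxy-4-methyl-2-[(4-methylpent-2-yn-1-yl)oxy]benzene | COc1cc(C(C)C)c(OCC#CC(C)C)cc1C | intermediate
8 | 1-(2-isopropyl-4-methoxy-5-methylphenoxy)-4-methylpentane-2,3-dione | COc1cc(C(C)C)c(OCC(=O)C(=O)C(C)C)cc1C | intermediate
9 | biacetyl (butane-2,3-dione) | CC(=O)C(C)=O | starting material
10 | lithium (Z)-enolate of 8 at the ArO–CH=C(OLi) position (chelated geometry assumed, of no consequence; not isolated) | COc1cc(C(C)C)c(O/C=C(\O[Li])C(=O)C(C)C)cc1C | intermediate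
11 | lithium alkoxide of 6-hydroxy-5-(2-isopropyl-4-methoxy-5-methylphenoxy)-2,6-dimethyloctane-3,4,7-trione (mixture of racemic diastereomers, not isolated) | COc1cc(C(C)C)c(OC(C(=O)C(=O)C(C)C)C(C)(O[Li])C(C)=O)cc1C | intermediate
12 | 2-(2-isopropyl-4-methoxy-5-methylphenoxy)-3,6-dihydroxy-6-isopropyl-3-methylcyclohexane-1,4-dione (mixture of racemic diastereomers, not isolated) | COc1cc(C(C)C)c(OC2C(=O)C(O)(C(C)C)CC(=O)C2(C)O)cc1C | intermediate
13 | 2-(2-isopropyl-4-methoxy-5-methylphenoxy)-6-isopropyl-3-methyl-1,4-benzoquinone | COc1cc(C(C)C)c(OC2=C(C)C(=O)C=C(C(C)C)C2=O)cc1C | intermediate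
14 | 2-(2-isopropyl-4-methoxy-5-methylphenoxy)-6-isopropyl-3-methylbenzene-1,4-diol | COc1cc(C(C)C)c(Oc2c(C)c(O)cc(C(C)C)c2O)cc1C | intermediate
15 | 2-(2-isopropyl-4-methoxy-5-methylphenoxy)-6-isopropyl-4-methoxy-3-methylphenol | COc1cc(C(C)C)c(Oc2c(C)c(OC)cc(C(C)C)c2O)cc1C | intermediate
16 | 2-bromo-6-isopropyl-4-methoxy-3-methylphenol | COc1cc(C(C)C)c(O)c(Br)c1C | intermediate
17 | 2-bromo-6-isopropyl-3-methyl-1,4-benzoquinone | CC(C)C1=CC(=O)C(C)=C(Br)C1=O | intermediate
18 | 2-[2-(2-isopropyl-4-methoxy-5-methylphenoxy)-6-isopropyl-4-methoxy-3-methylphenoxy]-6-isopropyl-3-methyl-1,4-benzoquinone | COc1cc(C(C)C)c(Oc2c(C)c(OC)cc(C(C)C)c2OC2=C(C)C(=O)C=C(C(C)C)C2=O)cc1C | target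

Total step count: 11
Longest linear sequence: 8 steps (1, 2, 4, 5, 6, 7, 8, 11)

Steps most likely to fail

Step 6 (proposed new method). What may go wrong:
- proton transfer from biacetyl to enolate 10, followed by self-condensation of biacetyl;
- retro-aldol of 11 before the ring closes;
- capture of the new tertiary alkoxide as a five-membered hemiketal on the isopropyl ketone and its dehydration to a furanone;
- incomplete loss of the second water.

Fallback, known chemistry: it sets out from 4-methoxythymol 3 and uses bromoquinone 17, both already in the route. The two are joined by the addition–elimination of step 11 (Cs2CO3, MeCN, 0 °C → rt), the phenoxide of 3 displacing bromide at the bromine-bearing quinone carbon. It comes back to the route at quinone 13. Ring B is then taken from a preformed thymol ring instead of being built, and no compound outside the list is made (F0).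

Step 11. What may go wrong: attack by a phenoxide shielded on both sides is slow, so degradation of the alkylquinone by base can outrun substitution (deprotonation at its ring methyl, conjugate addition at its unsubstituted carbon, electron transfer).

Fallback: it sets out from phenol 15 and replaces substitution by oxidative conjugate addition. 4-Methoxythymol 3 is oxidised with PhI(OAc)2 in aqueous MeCN to thymoquinone F1. With a catalytic amount of base, 15 adds to the unsubstituted ring carbon of F1 next to the methyl-bearing carbon, the less hindered of the two CH positions, to give hydroquinone adduct F2. A second equivalent of F1 oxidises F2 in the flask, and the fallback comes back to the route at target 18.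

Step 8. What may go wrong: insufficient discrimination between the two hydroxyls, double methylation, and aerial re-oxidation of the hydroquinone under base.

Fallback: it sets out from hydroquinone 14 and uses a bulky silyl group, which discriminates by size far better than MeI. TIPSCl and imidazole in DMF should silylate only the open hydroxyl to give mono-TIPS ether F3. Its remaining hindered phenol is coupled with 17 as in step 11 to give silylated trimer quinone F4. Desilylation with TBAF buffered with AcOH (THF, 0 °C) gives trimer phenol F5. Methylation of its single free hydroxyl (MeI, K2CO3, acetone) comes back to the route at target 18.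

Further compounds
F0 | step 6 | none | none
F1 | step 11 | thymoquinone (2-isopropyl-5-methyl-1,4-benzoquinone) | CC1=CC(=O)C(C(C)C)=CC1=O
F2 | step 11 | 2-[2-(2-isopropyl-4-methoxy-5-methylphenoxy)-6-isopropyl-4-methoxy-3-methylphenoxy]-6-isopropyl-3-methylbenzene-1,4-diol | COc1cc(C(C)C)c(Oc2c(C)c(OC)cc(C(C)C)c2Oc2c(C)c(O)cc(C(C)C)c2O)cc1C
F3 | step 8 | 2-(2-isopropyl-4-methoxy-5-methylphenoxy)-6-isopropyl-3-methyl-4-(triisopropylsilyloxy)phenol | COc1cc(C(C)C)c(Oc2c(C)c(O[Si](C(C)C)(C(C)C)C(C)C)cc(C(C)C)c2O)cc1C
F4 | step 8 | 2-[2-(2-isopropyl-4-methoxy-5-methylphenoxy)-6-isopropyl-3-methyl-4-(triisopropylsilyloxy)phenoxy]-6-isopropyl-3-methyl-1,4-benzoquinone | COc1cc(C(C)C)c(Oc2c(C)c(O[Si](C(C)C)(C(C)C)C(C)C)cc(C(C)C)c2OC2=C(C)C(=O)C=C(C(C)C)C2=O)cc1C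
F5 | step 8 | 2-[4-hydroxy-2-(2-isopropyl-4-methoxy-5-methylphenoxy)-6-isopropyl-3-methylphenoxy]-6-isopropyl-3-methyl-1,4-benzoquinone | COc1cc(C(C)C)c(Oc2c(C)c(O)cc(C(C)C)c2OC2=C(C)C(=O)C=C(C(C)C)C2=O)cc1C
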